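**Plan**

Labdane numbering: C1–C3 are the ring A CH2 groups, C4 the gem-dimethyl carbon, C5 and C10 the ring-fusion carbons, and C6–C9 the rest of ring B. C17 is the carboxyl carbon on C8, and C11–C15 is the side chain with C13 as its methyl-bearing CH.
Enabling feature: C10, the quaternary methyl-bearing fusion carbon, is bonded to C9, the ring B methine that holds the side chain and sits next to the C7=C8–C17O2H enoate. Read backwards, C10 is a tertiary radical born from a ring A C1=C10 alkene, and C9 is the β-carbon of a 2-alkylidene ester whose C7 carries an acetate that can leave.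
Cuts, in retrosynthetic order: the tert-butyl ester O–C bond, C9–C10 (ring B), C7–C8 (fragment union), then C5–C6 in the ring A fragment and C8–C17 and C8–C9 in the chain fragment.
Forward: ring A is bought as a cyclohexenone and gains its two-carbon arm. The citronellol chain becomes a C8≡C9 ynoate, the two are joined at C7–C8, and ring B closes last.
Stereochemistry: C13 comes from (S)-citronellol. C5 comes from an oxazaborolidine-catalysed ketone reduction relayed by a suprafacial [3,3] shift. C10 and C9 arise in the ring closure, from C5 and from the (Z)-alkene, and C7 is transient.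

Key step: step 11

Assumption: the C7 carbinol centre should form as a mixture of epimers. The mixture is carried on unseparated because step 11 erases this centre, so the SMILES of 15–20 carry no descriptor at C7.

**Route**

Step 1
Reactants: 1 2,4,4-trimethylcyclohex-2-en-1-one
Product: 2 (R)-2,4,4-trimethylcyclohex-2-en-1-ol
Conditions: (S)-2-methyl-CBS-oxazaborolidine (10 mol %), BH3·SMe2 (0.7 equiv), THF, −20 °C; aqueous work-up
Reagents that add atoms: none
Why: Corey–Bakshi–Shibata reduction, in which the methyl-bearing alkenyl flank of the enone acts as the large group and the ring CH2 as the small one, so that the (S)-catalyst should deliver hydride to the face that gives the (R)-carbinol by clean 1,2-reduction.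

Step 2
Reactants: 2 (R)-2,4,4-trimethylcyclohex-2-en-1-ol; 3 triethyl orthoacetate
Product: 5 ethyl 2-[(1S)-2,6,6-trimethylcyclohex-2-en-1-yl]acetate, via mixed ketene acetal 4 (not isolated)
Conditions: 3 (8 equiv), EtCO2H (10 mol %), xylene, 140 °C, EtOH distilled off
Reagents that add atoms: triethyl orthoacetate (3), CCOC(C)(OCC)OCC
Why: Johnson–Claisen rearrangement, in which orthoester exchange and loss of ethanol give ketene acetal 4 and its suprafacial [3,3] shift forms C5–C6 on the ring face that held the oxygen, turning the (R)-carbinol into the (S)-configured C5 and moving the alkene to C1=C10.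

Step 3
Reactants: 5 ethyl 2-[(1S)-2,6,6-trimethylcyclohex-2-en-1-yl]acetate
Product: 6 2-[(1S)-2,6,6-trimethylcyclohex-2-en-1-yl]acetaldehyde
Conditions: i-Bu2AlH (1.05 equiv), CH2Cl2, −78 °C; aq. potassium sodium tartrate
Reagents that add atoms: none
Why: Partial ester reduction with i-Bu2AlH, which at −78 °C halts at the aluminium hemiacetal that releases the aldehyde only on work-up, while C5 is not α to the carbonyl and cannot epimerise.

Step 4
Reactants: 7 (S)-citronellol
Product: 8 (S)-citronellol tert-butyldimethylsilyl ether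
Conditions: TBSCl, imidazole, CH2Cl2, 0 °C to rt
Reagents that add atoms: tert-butyldimethylsilyl chloride, CC(C)(C)[Si](C)(C)Cl
Why: Standard imidazole-promoted silylation of a primary alcohol, giving an ether that withstands ozone, n-BuLi and i-Bu2AlH.

Step 5
Reactants: 8 (S)-citronellol tert-butyldimethylsilyl ether
Product: 10 (4S)-6-(tert-butyldimethylsilyloxy)-4-methylhexanal, via secondary ozonide 9 (not isolated)
Conditions: O3, CH2Cl2, −78 °C; then PPh3, −78 °C to rt
Reagents that add atoms: ozone, [O-][O+]=O
Why: Ozonolysis with reductive work-up cleaves the only alkene to the aldehyde whose carbonyl carbon becomes C9, and C13 is remote from the reacting site.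

Step 6
Reactants: 10 (4S)-6-(tert-butyldimethylsilyloxy)-4-methylhexanal
Product: 11 (3S)-7,7-dibromo-1-(tert-butyldimethylsilyloxy)-3-methylhept-6-ene
Conditions: CBr4 (2 equiv), PPh3 (4 equiv), CH2Cl2, 0 °C
Reagents that add atoms: carbon tetrabromide, BrC(Br)(Br)Br
Why: First stage of the Corey–Fuchs reaction, a Wittig-type dibromomethylenation by the ylide formed from CBr4 and PPh3, which adds the carbon that becomes C8.

Step 7
Reactants: 11 (3S)-7,7-dibromo-1-(tert-butyldimethylsilyloxy)-3-methylhept-6-ene
Product: 13 tert-butyl (6S)-8-(tert-butyldimethylsilyloxy)-6-methyloct-2-ynoate, via lithium acetylide 12 (not isolated)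
Conditions: n-BuLi (2.1 equiv), THF, −78 °C; then Boc2O, −78 °C to rt; aqueous work-up
Reagents that add atoms: di-tert-butyl dicarbonate, CC(C)(C)OC(=O)OC(=O)OC(C)(C)C
Why: Second stage of the Corey–Fuchs reaction, in which elimination and bromine–lithium exchange give acetylide 12, whose acylation by Boc2O is a known route to tert-butyl alk-2-ynoates and brings in C17.

Step 8
Reactants: 13 tert-butyl (6S)-8-(tert-butyldimethylsilyloxy)-6-methyloct-2-ynoate; 6 2-[(1S)-2,6,6-trimethylcyclohex-2-en-1-yl]acetaldehyde
Product: 15 tert-butyl (2Z,6S)-8-(tert-butyldimethylsilyloxy)-2-{1-hydroxy-2-[(1S)-2,6,6-trimethylcyclohex-2-en-1-yl]ethyl}-6-methyloct-2-enoate (C7 epimers), via C8 diisobutylalumanyl enoate 14 (not isolated)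
Conditions: 13 (1.2 equiv), i-Bu2AlH (1.15 equiv), HMPA, THF, 0 °C; then 6 (1.0 equiv), 0 °C to rt; aq. potassium sodium tartrate
Reagents that add atoms: none
Why: Conjugate hydroalumination of an ynoate followed by vinylalumination of an aldehyde (a route to β-substituted Morita–Baylis–Hillman-type adducts), in which H and Al add syn across C8≡C9 to give 14 and C8 then attacks the aldehyde with retention so that C11 stays cis to the ester, while C7 forms without control and needs none.

Step 9
Reactants: 15 the C7 carbinol silyl ether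
Product: 16 tert-butyl (2Z,6S)-8-hydroxy-2-{1-hydroxy-2-[(1S)-2,6,6-trimethylcyclohex-2-en-1-yl]ethyl}-6-methyloct-2-enoate (C7,C15-diol)
Conditions: HF·pyridine, pyridine, THF, 0 °C to rt
Reagents that add atoms: none
Why: Fluoride-driven cleavage of the primary silyl ether under buffered conditions that leave the tert-butyl ester, the allylic alcohol and both alkenes untouched.

Step 10
Reactants: 16 the C7,C15-diol
Product: 17 tert-butyl (2Z,6S)-8-acetoxy-2-{1-acetoxy-2-[(1S)-2,6,6-trimethylcyclohex-2-en-1-yl]ethyl}-6-methyloct-2-enoate (C7,C15-diacetate)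
Conditions: Ac2O (3 equiv), pyridine, DMAP (5 mol %), CH2Cl2, 0 °C to rt
Reagents that add atoms: acetic anhydride, CC(=O)OC(C)=O
Why: Routine DMAP-catalysed acylation puts on in one operation the C15 acetate of the target and the C7 acetate that serves as leaving group in step 11.

Step 11
Reactants: 17 the C7,C15-diacetate
Product: 21 tert-butyl (5S,9R,10S,13S)-15-acetoxylabd-7-en-17-oate, via C10 tertiary radical 18 (not isolated), via bicyclic C8 radical 19 (not isolated), via bicyclic C8 ester enolate 20 (not isolated)
Conditions: Fe(acac)3 (30 mol %), PhSiH3 (3 equiv, slow addition), EtOH/THF 1:1 (0.01 M), 60 °C, Ar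
Reagents that add atoms: none
Why: Proposed new method: a trivalent iron hydride formed from Fe(acac)3 and PhSiH3 passes a hydrogen atom to C1 of the electron-rich C1=C10 alkene, the tertiary radical 18 attacks C9 (the β-carbon of the enoate) to give the ester-stabilised radical 19, divalent iron reduces 19 to enolate 20, and 20 expels the C7 acetate by E1cB, which restores trivalent iron and leaves the C7=C8 enoate. The closest known reactions are the iron hydride Giese cyclisation of alkenes tethered to acrylates and the intermolecular iron hydride hydroallylation of alkenes with Morita–Baylis–Hillman acetates, and what is new is their union in a ring closure onto a β-alkyl-substituted acceptor. Ring B closes 6-endo-trig, since the 5-exo mode would bond a nucleophilic radical to the fully substituted, polarity-mismatched C8 and leave an unstabilised secondary radical on C9. C10 is controlled by C5: in a chair-like transition state with the C5 arm equatorial on ring A, C9 bonds equatorially and the C10 methyl turns axial and anti to H5 (trans fusion), whereas axial attack would press C9 against the axial C4 methyl. C9 is controlled by the (Z)-alkene, because C11 lies trans to C7 across C8=C9 and therefore equatorial in that chair, which puts H9 axial and anti to the C10 methyl. The step needs site-selective initiation and cyclisation faster than radical reduction: the substrate offers only one electron-rich alkene, high dilution with slow silane addition keeps the hydride concentration low, and both C7 epimers converge on 21.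

Step 12
Reactants: 21 tert-butyl (5S,9R,10S,13S)-15-acetoxylabd-7-en-17-oate
Product: 22 (5S,9R,10S,13S)-15-acetoxylabd-7-en-17-oic acid (CNP0412535.1)
Conditions: CF3CO2H/CH2Cl2 (1:4), 0 °C to rt
Reagents that add atoms: none
Why: Acidolysis of the tert-butyl ester by E1-type loss of the tert-butyl cation frees the acid without base, so that the primary acetate, the electron-poor C7=C8 alkene and C9 stay as they are.

**Compound list**

1 | 2,4,4-trimethylcyclohex-2-en-1-one | CC1=CC(C)(C)CCC1=O | starting material
2 | (R)-2,4,4-trimethylcyclohex-2-en-1-ol | O[C@@H]1CCC(C)(C)C=C1C | intermediate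
3 | triethyl orthoacetate | CCOC(C)(OCC)OCC | starting material
4 | (R)-1-(1-ethoxyvinyloxy)-2,4,4-trimethylcyclohex-2-ene, mixed ketene acetal (not isolated) | C=C(OCC)O[C@@H]1CCC(C)(C)C=C1C | intermediate
5 | ethyl 2-[(1S)-2,6,6-trimethylcyclohex-2-en-1-yl]acetate | CCOC(=O)C[C@H]1C(C)(C)CCC=C1C | intermediate
6 | 2-[(1S)-2,6,6-trimethylcyclohex-2-en-1-yl]acetaldehyde | O=CC[C@H]1C(C)(C)CCC=C1C | intermediate
7 | (S)-citronellol | OCC[C@@H](C)CCC=C(C)C | starting material
8 | (S)-citronellol tert-butyldimethylsilyl ether | CC(C)(C)[Si](C)(C)OCC[C@@H](C)CCC=C(C)C | intermediate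
9 | secondary ozonide (1,2,4-trioxolane) of 8 (not isolated) | CC(C)(C)[Si](C)(C)OCC[C@@H](C)CCC1OOC(C)(C)O1 | intermediate
10 | (4S)-6-(tert-butyldimethylsilyloxy)-4-methylhexanal | CC(C)(C)[Si](C)(C)OCC[C@@H](C)CCC=O | intermediate
11 | (3S)-7,7-dibromo-1-(tert-butyldimethylsilyloxy)-3-methylhept-6-ene | CC(C)(C)[Si](C)(C)OCC[C@@H](C)CCC=C(Br)Br | intermediate
12 | lithium acetylide from 11 (not isolated) | CC(C)(C)[Si](C)(C)OCC[C@@H](C)CCC#C[Li] | intermediate
13 | tert-butyl (6S)-8-(tert-butyldimethylsilyloxy)-6-methyloct-2-ynoate | CC(C)(C)[Si](C)(C)OCC[C@@H](C)CCC#CC(=O)OC(C)(C)C | intermediate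
14 | C8 diisobutylalumanyl enoate, chain cis to the ester (not isolated) | CC(C)(C)[Si](C)(C)OCC[C@@H](C)CC/C=C(\C(=O)OC(C)(C)C)[Al](CC(C)C)CC(C)C | intermediate
15 | tert-butyl (2Z,6S)-8-(tert-butyldimethylsilyloxy)-2-{1-hydroxy-2-[(1S)-2,6,6-trimethylcyclohex-2-en-1-yl]ethyl}-6-methyloct-2-enoate, C7 epimers | CC(C)(C)[Si](C)(C)OCC[C@@H](C)CC/C=C(\C(=O)OC(C)(C)C)C(O)C[C@H]1C(C)(C)CCC=C1C | intermediate
16 | C7,C15-diol, C7 epimers | OCC[C@@H](C)CC/C=C(\C(=O)OC(C)(C)C)C(O)C[C@H]1C(C)(C)CCC=C1C | intermediate
17 | C7,C15-diacetate, C7 epimers (precursor of the key step) | CC(=O)OCC[C@@H](C)CC/C=C(\C(=O)OC(C)(C)C)C(OC(C)=O)C[C@H]1C(C)(C)CCC=C1C | intermediate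
18 | C10 tertiary radical (not isolated) | CC(=O)OCC[C@@H](C)CC/C=C(\C(=O)OC(C)(C)C)C(OC(C)=O)C[C@H]1C(C)(C)CCC[C]1C | intermediate
19 | bicyclic C8 radical (not isolated) | CC(=O)OCC[C@@H](C)CC[C@H]1[C](C(=O)OC(C)(C)C)C(OC(C)=O)C[C@H]2C(C)(C)CCC[C@]12C | intermediate
20 | bicyclic C8 ester enolate, iron-bound, written as the anion (not isolated) | CC(=O)OCC[C@@H](C)CC[C@H]1C(=C([O-])OC(C)(C)C)C(OC(C)=O)C[C@H]2C(C)(C)CCC[C@]12C | intermediate
21 | tert-butyl (5S,9R,10S,13S)-15-acetoxylabd-7-en-17-oate (product of the key step) | CC(=O)OCC[C@@H](C)CC[C@H]1C(C(=O)OC(C)(C)C)=CC[C@H]2C(C)(C)CCC[C@]12C | intermediate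
22 | (5S,9R,10S,13S)-15-acetoxylabd-7-en-17-oic acid | CC(=O)OCC[C@@H](C)CC[C@H]1C(C(=O)O)=CC[C@H]2C(C)(C)CCC[C@]12C | target

**Step count**

Total steps: 12. The longest linear sequence is 9 steps (steps 4–12, from (S)-citronellol). The ring A branch (steps 1–3) joins at step 8.

**Steps most likely to fail**

1. Step 11.
What may go wrong: bonding between a tertiary radical and a β-alkyl-substituted, α-branched acceptor may be slow, so premature reduction of the C10 radical could compete. Protonation of the enolate may outrun acetate loss for the C7 epimer whose acetate lies equatorial. The facial bias at C10 may be too small.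
Fallback (raises the acceptor to the C7 ketone level and separates ring closure from alkene placement):
From diol 16, selective acylation of the primary hydroxyl (AcCl, 2,4,6-collidine, CH2Cl2, −78 °C) should give the C15 monoacetate F1. Dess–Martin oxidation then gives the (Z)-alkylidene β-keto ester F2. The established reductive Giese cyclisation (Fe(acac)3, PhSiH3, EtOH, 60 °C) closes the same C9–C10 bond onto this doubly activated alkene and stops at the bicyclic β-keto ester F3. NaH and PhNTf2 (THF, 0 °C) convert this into the C7 enol triflate F4. Formate reduction (Pd(OAc)2, PPh3, HCO2H, Et3N, DMF, 60 °C) replaces the triflate by hydrogen and returns to the route at 21.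

2. Step 8.
What may go wrong: the alkene geometry may erode through equilibration of the vinylalane by way of its allenolate form. Ester or aldehyde reduction by free hydride may compete. Addition to the β-branched aldehyde may be sluggish.
Fallback (fixes the geometry in an isolable alkenyl halide):
From ynoate 13, syn-hydrostannation (Bu3SnH, Pd(PPh3)4, THF, 0 °C) should give the α-tributylstannyl enoate F5. Treatment with I2 (CH2Cl2, 0 °C) exchanges tin for iodine with retention to give the α-iodo enoate F6. Nozaki–Hiyama–Kishi coupling of the iodide with aldehyde 6 (CrCl2, NiCl2 cat., DMF, rt) returns to the route at 15.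

3. Step 2.
What may go wrong: the sigmatropic shift onto the alkene terminus next to the gem-dimethyl carbon may be slow at 140 °C, so acid-promoted dehydration of the allylic alcohol could take over.
Fallback (anionic, low-temperature Ireland–Claisen variant):
From alcohol 2, acetylation (Ac2O, pyridine) gives the allylic acetate F7. LiN(i-Pr)2 and TBSCl (THF/HMPA, −78 °C) give the silyl ketene acetal F8. Warming in toluene brings about the suprafacial shift to the silyl ester F9, and aqueous K2CO3 followed by acidification frees the acid F10. Treatment with EtI and K2CO3 in DMF returns to the route at 5.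

**Further compounds**

F1 | step 11 | tert-butyl (2Z,6S)-8-acetoxy-2-{1-hydroxy-2-[(1S)-2,6,6-trimethylcyclohex-2-en-1-yl]ethyl}-6-methyloct-2-enoate | CC(=O)OCC[C@@H](C)CC/C=C(\C(=O)OC(C)(C)C)C(O)C[C@H]1C(C)(C)CCC=C1C
F2 | step 11 | tert-butyl (2Z,6S)-8-acetoxy-6-methyl-2-{2-[(1S)-2,6,6-trimethylcyclohex-2-en-1-yl]acetyl}oct-2-enoate | CC(=O)OCC[C@@H](C)CC/C=C(\C(=O)OC(C)(C)C)C(=O)C[C@H]1C(C)(C)CCC=C1C
F3 | step 11 | tert-butyl (5S,9S,10R,13S)-15-acetoxy-7-oxolabdan-17-oate, C8 enolisable | CC(=O)OCC[C@@H](C)CC[C@H]1C(C(=O)OC(C)(C)C)C(=O)C[C@H]2C(C)(C)CCC[C@]12C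
F4 | step 11 | tert-butyl (5S,9R,10S,13S)-15-acetoxy-7-(trifluoromethylsulfonyloxy)labd-7-en-17-oate | CC(=O)OCC[C@@H](C)CC[C@H]1C(C(=O)OC(C)(C)C)=C(OS(=O)(=O)C(F)(F)F)C[C@H]2C(C)(C)CCC[C@]12C
F5 | step 8 | tert-butyl (6S)-8-(tert-butyldimethylsilyloxy)-6-methyl-2-(tributylstannyl)oct-2-enoate, chain cis to the ester | CC(C)(C)[Si](C)(C)OCC[C@@H](C)CC/C=C(\C(=O)OC(C)(C)C)[Sn](CCCC)(CCCC)CCCC
F6 | step 8 | tert-butyl (6S)-8-(tert-butyldimethylsilyloxy)-2-iodo-6-methyloct-2-enoate, chain cis to the ester | CC(C)(C)[Si](C)(C)OCC[C@@H](C)CC/C=C(\C(=O)OC(C)(C)C)I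
F7 | step 2 | (R)-2,4,4-trimethylcyclohex-2-en-1-yl acetate | CC(=O)O[C@@H]1CCC(C)(C)C=C1C
F8 | step 2 | tert-butyldimethylsilyl ketene acetal of F7 | C=C(O[Si](C)(C)C(C)(C)C)O[C@@H]1CCC(C)(C)C=C1C
F9 | step 2 | tert-butyldimethylsilyl 2-[(1S)-2,6,6-trimethylcyclohex-2-en-1-yl]acetate | CC(C)(C)[Si](C)(C)OC(=O)C[C@H]1C(C)(C)CCC=C1C
F10 | step 2 | 2-[(1S)-2,6,6-trimethylcyclohex-2-en-1-yl]acetic acid | OC(=O)C[C@H]1C(C)(C)CCC=C1C
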